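## Analysis of the target

Compound 18 is a biflavonol: two 3-hydroxy-2-arylchromen-4-one units joined by a diaryl ether oxygen between C4′ of ring B of unit 1 and C4′ of ring B of unit 2. Unit 1 carries OMe at C7 and OH at C3, C5 and C3′; unit 2 carries OH at C3, C5 and C7 and OMe at C3′. The two halves therefore differ only in which oxygens are methylated. There is no stereocentre, so the problem is one of regiochemistry and of telling two nearly identical halves apart. The four phenols and the two enolic 3-hydroxy-4-pyranone units are oxidised easily in base and air, so they should appear only in the last step. The difficulties are the two phloroglucinol-type rings A (clean electrophilic C-acylation needs heavy protecting-group traffic), the differentiation of the two C7 oxygens and of the two rings B, and a diaryl ether with oxygen ortho to the bridge on both sides. The strategy rests on one feature: in each unit C4a lies between the oxygen-bearing carbons C5 and C8a, with the third oxygen at C7 para to it. Every oxygen of ring A is thus ortho or para to the carbon that carries the C4 carbonyl, so an acyl group at C4a activates all three positions towards nucleophilic substitution. The rings A can then be taken from 2,6-difluoro-4-methoxyphenyl and 2,4,6-trifluorophenyl ketones, with O1–C8a made by displacement of fluoride.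

## Retrosynthetic reasoning

**18 from 17.** The four O–CH2Ph bonds are cut last. The phenols at C5 and C3′ of unit 1 and at C5 and C7 of unit 2 stay masked as benzyl ethers until the end, so the air-sensitive polyphenol is exposed only once. The forward step is one hydrogenolysis that must spare the two methyl ethers, the diaryl ether and both C2=C3 bonds.

**17 from 15.** The two C3–O bonds are cut. Without the C3 oxygen each unit is a plain flavone, which a 1,3-diketone can deliver. The forward step has to oxygenate C3 of both units: epoxidation of C2=C3 to the bis-epoxide 16, then acid-catalysed isomerisation.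

**15 from 14.** The C5–O bond of unit 1 and the C5–O and C7–O bonds of unit 2 are traced back to C–F bonds. Each of these carbons is ortho or para to the pyranone carbonyl, so fluorine here is a latent oxygen. The forward step exchanges three fluorines for benzyloxy groups without opening the pyranones. The C7 methoxy group of unit 1 is already in place, which is what distinguishes the two rings A.

**14 from 13 (key disconnection).** Both O1–C8a bonds are cut, opening both rings C to the bis(1,3-diketone) 13. This is the place to cut because the remaining skeleton is then only C–C bonds between carbonyl carbons, made by enolate chemistry. Ring A never has to act as a nucleophile, and one operation builds two rings. The forward reaction must make each enolate oxygen displace an ortho fluoride within its own half of the molecule.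

**13 from 10 and 11.** The C2–C3 bond of unit 2 is cut. Forward, the enolate of ketone 11 is acylated by the methyl ester of 10 in a Claisen condensation.

**10 from 7 and 3, through 9.** The C2–C3 bond of unit 1 is cut. The two acyl carbons on the diaryl ether must be distinguishable, and an aldehyde and a methyl ester are: at −78 °C an enolate adds to the aldehyde only. Aldol addition of the enolate of 3 to 7 gives 9, and oxidation gives diketone 10. Two esters of different size would not serve, because an ester hindered enough to survive the first condensation would not acylate an enolate in the second.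

**7 from 5 and 6.** The diaryl ether C–O bond at C4′ of ring B of unit 1 is cut. The formyl group para to fluorine in 5 is chosen because it makes this substitution dependable. An ester in its place, next to an ortho alkoxy group, would activate the fluoride too weakly.

**5 from 4, and 3 from 1.** The O–benzyl bond of 5 leads to the fluorophenol 4. The aryl–acetyl bond of 3 leads to 1, whose C–H between the two fluorines is the most acidic site and can be metalated and acetylated.

## Alternatives that were turned down

**Alternative 1:** Ring A of unit 2 is cut between C4a and its oxygen-bearing neighbour (C5 or C8a, which are equivalent) and traced to an open polyketide chain stored as the 4-hydroxy-2-pyrone A1.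
- **Key step:** Mg(OMe)2 in methanol opens the lactone of A1 to a magnesium-chelated triketo ester. The methylene between its two distal ketones attacks the ester carbon (Claisen cyclisation), and aromatisation gives the 2′,4′,6′-trihydroxychalcone A2.
- **For:** Ring A is made with all three oxygens in place and with no aromatic substitution. A2 is one Algar–Flynn–Oyamada oxidation away from a flavonol, so O1–C2 and the C3 hydroxyl come together. On this point it is stronger than the chosen route, which needs a separate C3 oxygenation (step 9).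
- **Against:** The same triketo ester can close by aldol attack instead, giving a resorcylate. The cinnamoyl enone is exposed to methoxide. The oxidative cyclisation of a chalcone with two free ortho hydroxyls can divert to an aurone, so phenols would have to be protected first. Only unit 2 is made; unit 1 would need a second full sequence from the dioxolane-masked aldehyde, including a selective 7-O-methylation.
- **Comparison:** The sequence is long and linear. The chosen route closes both pyranones of 13 in one operation and offers brevity and convergence in place of the built-in C3 oxygen.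

**Alternative 2:** Ring C of unit 1 is cut at C4a–C4, C4–C3 and O1–C2 into three components: the symmetric iodoresorcinol A3, carbon monoxide and the terminal alkyne A4.
- **Key step:** PdCl2(PPh3)2 in Et2NH under CO. Zerovalent palladium inserts into the C–I bond of A3, CO insertion gives a divalent acylpalladium species, coupling with A4 gives an ortho-hydroxyaryl ynone, and the amine promotes oxa-Michael closure to flavone A5.
- **For:** Three bonds form in one step. The C5 hydroxyl appears free, and the symmetry of A3 removes any regiochemical question. The silyl-capped second alkyne of A5 is ready for a second annulation. It is stronger than the chosen route in needing no fluoride exchange and in leaving ring A unprotected.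
- **Against:** A3 is an electron-rich aryl iodide with both ortho positions substituted, so oxidative addition and CO insertion are slow. Direct alkyne coupling without CO, and five-membered closure to an aurone, compete. A4 needs two differentiated alkynes on the diaryl ether. The annulation must be run twice, and both C3 positions still have to be oxygenated afterwards.
- **Comparison:** The chosen route reaches the same oxidation level (14, then 15) without palladium or CO and makes both rings C at once. What it gives up is the direct, protecting-group-free C5 hydroxyl.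

**Alternative 3:** Ring C of unit 2 is cut at C3–C4 and O1–C2. Ring A comes from the salicylate acetonide A6, and C2, C3 and ring B from the benzyloxyacetyl ketone A7.
- **Key step:** The lithium enolate of A7 (from LiN(SiMe3)2) attacks the lactone carbonyl of A6. Collapse of the adduct releases acetone and a phenoxide. Acid in the same pot condenses the phenol with the ring B ketone to give the 3-benzyloxyflavone A8.
- **For:** Every oxygen, including the one at C3, is in place before ring closure, and each bond-forming event is classical carbonyl chemistry. It is stronger than the chosen route in certainty of functional-group outcome: no fluoride exchange and no dioxirane.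
- **Against:** The carbonyl of A6 is flanked by a benzyloxy group and the ring oxygen, so it is hindered and electron-rich and needs excess enolate. The aryl bromide of A8 must then be turned into a second benzyloxyacetyl ketone in the presence of a flavone, and the whole sequence repeated with a second, differently alkylated benzodioxinone.
- **Comparison:** The route is linear and roughly twice as long. The chosen route offers one twofold ring closure and purchasable fluoro ketones in place of this step-by-step certainty.

Key step: step 7

Assumption: compounds 1, 4, 6 and 11 are taken as purchased, and 9 is made and used as the racemate because its only stereocentre is removed in step 5.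

## Route

**Step 1**
Reactants: 1 3,5-difluoroanisole
Product: 3 1-(2,6-difluoro-4-methoxyphenyl)ethan-1-one, via (2,6-difluoro-4-methoxyphenyl)lithium 2 (not isolated)
Conditions: n-BuLi, THF, −78 °C; then MeC(O)N(OMe)Me, −78 → 0 °C; 1 M HCl
Reagents that add atoms: N-methoxy-N-methylacetamide, CC(=O)N(C)OC
Why: Directed ortho-metalation: the C–H between the two fluorines of 1 is the most acidic, so deprotonation at −78 °C gives 2 before benzyne formation can set in. The N-methoxy-N-methylamide acylates 2 through a chelated tetrahedral adduct that releases the ketone only on acidic work-up, so no tertiary alcohol forms.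

**Step 2**
Reactants: 4 4-fluoro-3-hydroxybenzaldehyde
Product: 5 3-(benzyloxy)-4-fluorobenzaldehyde
Conditions: BnBr, K2CO3, DMF, rt
Reagents that add atoms: benzyl bromide, BrCc1ccccc1
Why: Williamson ether synthesis on the phenoxide; at room temperature benzylation is far faster than any attack of the phenoxide on the aryl fluoride, and the aldehyde is inert to carbonate.

**Step 3**
Reactants: 5 3-(benzyloxy)-4-fluorobenzaldehyde; 6 methyl 4-hydroxy-3-methoxybenzoate (methyl vanillate)
Product: 7 methyl 4-[2-(benzyloxy)-4-formylphenoxy]-3-methoxybenzoate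
Conditions: K2CO3, DMSO, 110 °C
Reagents that add atoms: none
Why: Nucleophilic aromatic substitution by addition–elimination: the formyl group para to fluorine stabilises the Meisenheimer adduct and the phenoxide of 6 displaces fluoride. The methyl ester and the benzyl ether are inert to carbonate in dry DMSO.

**Step 4**
Reactants: 3 1-(2,6-difluoro-4-methoxyphenyl)ethan-1-one; 7 methyl 4-[2-(benzyloxy)-4-formylphenoxy]-3-methoxybenzoate
Product: 9 methyl 4-{2-(benzyloxy)-4-[3-(2,6-difluoro-4-methoxyphenyl)-1-hydroxy-3-oxopropyl]phenoxy}-3-methoxybenzoate (racemic), via lithium enolate 8 (not isolated)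
Conditions: 3, LiN(SiMe3)2, THF, −78 °C; then 7, −78 °C; AcOH, −78 °C
Reagents that add atoms: none
Why: Aldol addition of a preformed lithium enolate: at −78 °C enolate 8 adds to the aldehyde of 7 much faster than to its methyl ester, and the cold quench prevents retro-aldol reaction and dehydration. The carbinol carbon of 9 forms as a racemate and is erased in step 5.

**Step 5**
Reactants: 9 methyl 4-{2-(benzyloxy)-4-[3-(2,6-difluoro-4-methoxyphenyl)-1-hydroxy-3-oxopropyl]phenoxy}-3-methoxybenzoate
Product: 10 methyl 4-{2-(benzyloxy)-4-[3-(2,6-difluoro-4-methoxyphenyl)-3-oxopropanoyl]phenoxy}-3-methoxybenzoate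
Conditions: 2-iodoxybenzoic acid (IBX), EtOAc, 75 °C
Reagents that add atoms: none
Why: Oxidation of a β-hydroxy ketone to the 1,3-diketone by a hypervalent iodine reagent. No base is present, so the ortho-fluoro ketone can neither cyclise nor be substituted, and the benzyl ether and ester are untouched.

**Step 6**
Reactants: 10 methyl 4-{2-(benzyloxy)-4-[3-(2,6-difluoro-4-methoxyphenyl)-3-oxopropanoyl]phenoxy}-3-methoxybenzoate; 11 1-(2,4,6-trifluorophenyl)ethan-1-one
Product: 13 1-[3-(benzyloxy)-4-{2-methoxy-4-[3-oxo-3-(2,4,6-trifluorophenyl)propanoyl]phenoxy}phenyl]-3-(2,6-difluoro-4-methoxyphenyl)propane-1,3-dione, via lithium enolate 12 (not isolated)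
Conditions: 11 (2.5 equiv), LiN(SiMe3)2 (4.6 equiv), THF, −78 °C; then 10, −78 °C → rt; AcOH
Reagents that add atoms: none
Why: Crossed Claisen condensation: enolate 12 is acylated by the methyl ester of 10, and deprotonation of the new diketone drives the reaction. The base is in excess over every acidic site, so the diketone of 10, the product and all of 11 stay as lithium enolates; in that form the fluoroaryl rings are too electron-rich for the liberated LiOMe to substitute.

**Step 7**
Reactants: 13 1-[3-(benzyloxy)-4-{2-methoxy-4-[3-oxo-3-(2,4,6-trifluorophenyl)propanoyl]phenoxy}phenyl]-3-(2,6-difluoro-4-methoxyphenyl)propane-1,3-dione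
Product: 14 2-{3-(benzyloxy)-4-[4-(5,7-difluoro-4-oxo-4H-chromen-2-yl)-2-methoxyphenoxy]phenyl}-5-fluoro-7-methoxy-4H-chromen-4-one
Conditions: K2CO3, DMF (dry, amine-free, 0.02 M), 60 °C
Reagents that add atoms: none
Why: Carbonate deprotonates both diketones; in each enolate the oxygen on the carbon next to ring B adds to an ortho C–F carbon of the fluoroaryl ketone, giving a Meisenheimer adduct whose charge is taken up by the adjacent C4 carbonyl, and loss of fluoride restores the aromatic ring A (intramolecular addition–elimination). The closest known reaction is the base-mediated cyclisation of 1-(2-fluoroaryl)-1,3-diketones to chromones and flavones. Ring C of unit 1 and ring C of unit 2 are each closed in the six-membered mode by O-attack at C8a, forming O1–C8a (an endo-trig closure with respect to the C8a=C4a bond conjugated with C4=O). No stereocentre is formed. O- rather than C-cyclisation is secured by ring size, since attack by the central carbon or by the other oxygen would give a four-membered ring. No choice between fluorines arises, because the two ortho fluorines of each ring are equivalent and the para fluorine of unit 2 cannot be reached within the molecule. Closure must outrun substitution between molecules, which the intramolecular six-membered geometry, the dilution and a temperature at which DMF is not yet a source of dimethylamine should secure. The three fluorines left in 14 meet only carbonate, a poor nucleophile, under dry conditions.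

**Step 8**
Reactants: 14 2-{3-(benzyloxy)-4-[4-(5,7-difluoro-4-oxo-4H-chromen-2-yl)-2-methoxyphenoxy]phenyl}-5-fluoro-7-methoxy-4H-chromen-4-one
Product: 15 5-(benzyloxy)-2-{3-(benzyloxy)-4-[4-(5,7-bis(benzyloxy)-4-oxo-4H-chromen-2-yl)-2-methoxyphenoxy]phenyl}-7-methoxy-4H-chromen-4-one
Conditions: BnOH, NaH, THF, 0 → 60 °C
Reagents that add atoms: benzyl alcohol (used as sodium benzyloxide), OCc1ccccc1
Why: Nucleophilic aromatic substitution: the remaining fluorines are ortho (C5 of both units) and para (C7 of unit 2) to the C4 carbonyl, so benzyloxide displaces all three by addition–elimination. Addition of the alkoxide at C2 is hindered by the 2-aryl group and reversible, and the methoxy groups are not leaving groups here.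

**Step 9**
Reactants: 15 5-(benzyloxy)-2-{3-(benzyloxy)-4-[4-(5,7-bis(benzyloxy)-4-oxo-4H-chromen-2-yl)-2-methoxyphenoxy]phenyl}-7-methoxy-4H-chromen-4-one
Product: 17 5-(benzyloxy)-2-{3-(benzyloxy)-4-[4-(5,7-bis(benzyloxy)-3-hydroxy-4-oxo-4H-chromen-2-yl)-2-methoxyphenoxy]phenyl}-3-hydroxy-7-methoxy-4H-chromen-4-one, via bis(2,3-epoxide) 16 (not isolated)
Conditions: dimethyldioxirane (acetone), CH2Cl2, 0 °C → rt; then p-TsOH (cat.), CH2Cl2, rt
Reagents that add atoms: dimethyldioxirane, CC1(C)OO1
Why: Electrophilic epoxidation of the enol-ether-like C2=C3 bond of each flavone gives 16; catalytic acid opens each oxirane at C2 to the oxocarbenium ion stabilised by O1 and ring B, and loss of H3 gives the 3-hydroxy-4-pyranone. This is the known dioxirane route from flavones to flavonols. The stereocentres of 16 (each oxirane cis by necessity, mixture of diastereomers) vanish in the isomerisation.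

**Step 10**
Reactants: 17 5-(benzyloxy)-2-{3-(benzyloxy)-4-[4-(5,7-bis(benzyloxy)-3-hydroxy-4-oxo-4H-chromen-2-yl)-2-methoxyphenoxy]phenyl}-3-hydroxy-7-methoxy-4H-chromen-4-one
Product: 18 3,5-dihydroxy-2-{3-hydroxy-4-[2-methoxy-4-(3,5,7-trihydroxy-4-oxo-4H-chromen-2-yl)phenoxy]phenyl}-7-methoxy-4H-chromen-4-one
Conditions: H2 (1 atm), Pd/C, THF–MeOH, rt
Reagents that add atoms: none
Why: Hydrogenolysis of the four benzyl aryl ethers on Pd/C. The methyl ethers, the diaryl ether and the tetrasubstituted, conjugated C2=C3 bonds should not be reduced under one atmosphere of hydrogen at room temperature.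

## Compound list

1 | 3,5-difluoroanisole | COc1cc(F)cc(F)c1 | starting material
2 | (2,6-difluoro-4-methoxyphenyl)lithium | [Li]c1c(F)cc(OC)cc1F | intermediate
3 | 1-(2,6-difluoro-4-methoxyphenyl)ethan-1-one | CC(=O)c1c(F)cc(OC)cc1F | intermediate
4 | 4-fluoro-3-hydroxybenzaldehyde | O=Cc1ccc(F)c(O)c1 | starting material
5 | 3-(benzyloxy)-4-fluorobenzaldehyde | O=Cc1ccc(F)c(OCc2ccccc2)c1 | intermediate
6 | methyl 4-hydroxy-3-methoxybenzoate (methyl vanillate) | COC(=O)c1ccc(O)c(OC)c1 | starting material
7 | methyl 4-[2-(benzyloxy)-4-formylphenoxy]-3-methoxybenzoate | COC(=O)c1ccc(Oc2ccc(C=O)cc2OCc2ccccc2)c(OC)c1 | intermediate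
8 | lithium 1-(2,6-difluoro-4-methoxyphenyl)ethen-1-olate | [Li+].[O-]C(=C)c1c(F)cc(OC)cc1F | intermediate
9 | methyl 4-{2-(benzyloxy)-4-[3-(2,6-difluoro-4-methoxyphenyl)-1-hydroxy-3-oxopropyl]phenoxy}-3-methoxybenzoate (racemic) | COC(=O)c1ccc(Oc2ccc(C(O)CC(=O)c3c(F)cc(OC)cc3F)cc2OCc2ccccc2)c(OC)c1 | intermediate
10 | methyl 4-{2-(benzyloxy)-4-[3-(2,6-difluoro-4-methoxyphenyl)-3-oxopropanoyl]phenoxy}-3-methoxybenzoate | COC(=O)c1ccc(Oc2ccc(C(=O)CC(=O)c3c(F)cc(OC)cc3F)cc2OCc2ccccc2)c(OC)c1 | intermediate
11 | 1-(2,4,6-trifluorophenyl)ethan-1-one | CC(=O)c1c(F)cc(F)cc1F | starting material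
12 | lithium 1-(2,4,6-trifluorophenyl)ethen-1-olate | [Li+].[O-]C(=C)c1c(F)cc(F)cc1F | intermediate
13 | 1-[3-(benzyloxy)-4-{2-methoxy-4-[3-oxo-3-(2,4,6-trifluorophenyl)propanoyl]phenoxy}phenyl]-3-(2,6-difluoro-4-methoxyphenyl)propane-1,3-dione | COc1cc(F)c(C(=O)CC(=O)c2ccc(Oc3ccc(C(=O)CC(=O)c4c(F)cc(F)cc4F)cc3OC)c(OCc5ccccc5)c2)c(F)c1 | intermediate
14 | 2-{3-(benzyloxy)-4-[4-(5,7-difluoro-4-oxo-4H-chromen-2-yl)-2-methoxyphenoxy]phenyl}-5-fluoro-7-methoxy-4H-chromen-4-one | COc1cc(F)c2c(=O)cc(-c3ccc(Oc4ccc(-c5cc(=O)c6c(F)cc(F)cc6o5)cc4OC)c(OCc7ccccc7)c3)oc2c1 | intermediate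
15 | 5-(benzyloxy)-2-{3-(benzyloxy)-4-[4-(5,7-bis(benzyloxy)-4-oxo-4H-chromen-2-yl)-2-methoxyphenoxy]phenyl}-7-methoxy-4H-chromen-4-one | COc1cc(OCc8ccccc8)c2c(=O)cc(-c3ccc(Oc4ccc(-c5cc(=O)c6c(OCc7ccccc7)cc(OCc7ccccc7)cc6o5)cc4OC)c(OCc7ccccc7)c3)oc2c1 | intermediate
16 | bis(2,3-epoxide) of 15: 6-(benzyloxy)-1a-{3-(benzyloxy)-4-[4-(4,6-bis(benzyloxy)-7-oxo-7,7a-dihydro-1aH-oxireno[2,3-b]chromen-1a-yl)-2-methoxyphenoxy]phenyl}-4-methoxy-1a,7a-dihydro-7H-oxireno[2,3-b]chromen-7-one (each oxirane cis-fused; mixture of racemic diastereomers) | COc1cc(OCc2ccccc2)c2C(=O)C3OC3(c3ccc(Oc4ccc(C56Oc7cc(OCc8ccccc8)cc(OCc8ccccc8)c7C(=O)C5O6)cc4OC)c(OCc4ccccc4)c3)Oc2c1 | intermediate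
17 | 5-(benzyloxy)-2-{3-(benzyloxy)-4-[4-(5,7-bis(benzyloxy)-3-hydroxy-4-oxo-4H-chromen-2-yl)-2-methoxyphenoxy]phenyl}-3-hydroxy-7-methoxy-4H-chromen-4-one | COc1cc(OCc2ccccc2)c2c(=O)c(O)c(-c3ccc(Oc4ccc(-c5oc6cc(OCc7ccccc7)cc(OCc7ccccc7)c6c(=O)c5O)cc4OC)c(OCc7ccccc7)c3)oc2c1 | intermediate
18 | 3,5-dihydroxy-2-{3-hydroxy-4-[2-methoxy-4-(3,5,7-trihydroxy-4-oxo-4H-chromen-2-yl)phenoxy]phenyl}-7-methoxy-4H-chromen-4-one | COc1cc(O)c2c(=O)c(O)c(-c3ccc(Oc4ccc(-c5oc6cc(O)cc(O)c6c(=O)c5O)cc4OC)c(O)c3)oc2c1 | target

## Step count and least certain steps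

Total: 10 steps. Longest linear sequence: 9 steps (steps 2 to 10, from 4). Step 1 is a one-step side branch that joins at step 4.

**Step 7 (key step).** The most likely failure is substitution between molecules at the para fluorine of the trifluorophenyl ketone. That fluorine is activated but cannot take part in ring closure, so an enolate oxygen of a second molecule, hydroxide from wet carbonate or dimethylamine from DMF could attack it. A slow second closure would add mixtures.

The fallback removes that fluorine from the design. It sets out from 3 and 10 and returns at 15. Ketone 3 is demethylated with BBr3 (CH2Cl2, −78 °C → rt) to 1-(2,6-difluoro-4-hydroxyphenyl)ethan-1-one F1. Benzylation (BnBr, K2CO3, DMF) gives 1-[4-(benzyloxy)-2,6-difluorophenyl]ethan-1-one F2. Its enolate, lithium 1-[4-(benzyloxy)-2,6-difluorophenyl]ethen-1-olate F3, made with LiN(SiMe3)2, is condensed with 10 as in step 6. This gives 1-[4-(benzyloxy)-2,6-difluorophenyl]-3-(4-{2-(benzyloxy)-4-[3-(2,6-difluoro-4-methoxyphenyl)-3-oxopropanoyl]phenoxy}-3-methoxyphenyl)propane-1,3-dione F4, in which no fluorine is para to a ketone. K2CO3 in DMF closes both rings to 7-(benzyloxy)-2-{4-[2-(benzyloxy)-4-(5-fluoro-7-methoxy-4-oxo-4H-chromen-2-yl)phenoxy]-3-methoxyphenyl}-5-fluoro-4H-chromen-4-one F5. Exchange of its two C5 fluorines with NaOCH2Ph (from BnOH and NaH) gives 15.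

**Step 6.** Acyl transfer to the electron-rich, anionic benzoate may be slow. Long exposure at room temperature could then allow attack of LiOMe on a fluoroarene or early, partial ring closure.

The fallback avoids alkoxide release. It sets out from 10 and returns at 13. Me3SnOH (1,2-dichloroethane, 80 °C) cleaves the methyl ester under nearly neutral conditions to 4-{2-(benzyloxy)-4-[3-(2,6-difluoro-4-methoxyphenyl)-3-oxopropanoyl]phenoxy}-3-methoxybenzoic acid F6. 1,1′-Carbonyldiimidazole in THF converts the acid into 1-(2-(benzyloxy)-4-{4-[(1H-imidazol-1-yl)carbonyl]-2-methoxyphenoxy}phenyl)-3-(2,6-difluoro-4-methoxyphenyl)propane-1,3-dione F7; the chelated enol of the diketone is a far poorer partner for this reagent than the carboxylic acid. F7 is added to an excess of 12 at −78 °C and gives 13 with loss of imidazole.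

**Step 8.** Benzyloxide may add at C2 and open a pyranone, and the last displacement on each ring is slowed by the alkoxy group already present. Forcing conditions would then lead to cleavage of the diketone formed by ring opening.

The fallback replaces the hard alkoxide at the hindered C5 positions by a weakly basic hydroxide surrogate. It sets out from 14 and returns at 15. One equivalent of BnOH with K2CO3 in DMF (0 °C → rt) should exchange only the most reactive fluorine, at C7 of unit 2 (para to C4=O and unhindered), giving 7-(benzyloxy)-2-{4-[2-(benzyloxy)-4-(5-fluoro-7-methoxy-4-oxo-4H-chromen-2-yl)phenoxy]-3-methoxyphenyl}-5-fluoro-4H-chromen-4-one F5. Acetohydroxamic acid with K2CO3 in DMSO at 80 °C (O-arylation, then Lossen-type fragmentation to the phenoxide) converts both C5 fluorines into phenols. The product is 7-(benzyloxy)-2-{4-[2-(benzyloxy)-4-(5-hydroxy-7-methoxy-4-oxo-4H-chromen-2-yl)phenoxy]-3-methoxyphenyl}-5-hydroxy-4H-chromen-4-one F8. BnBr with K2CO3 in DMF at 60 °C benzylates the two chelated phenols to give 15.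

**Step 9.** The excess dioxirane needed for two conjugated C2=C3 bonds may oxidise benzylic C–H bonds of the four benzyl ethers, or the second epoxidation may stay incomplete.

The fallback uses carbanion chemistry in place of an electrophilic oxidant. It sets out from 15 and returns at 17. LiN(i-Pr)2 (THF, −78 °C) removes H3 of both flavones to give the 3,3″-dilithio derivative of 15 F9. B(OMe)3 traps it as the 3,3″-bis(dimethoxyboryl) derivative of 15 F10. H2O2 in AcOH oxidises both C–B bonds and gives 17.

## Further compounds

F1 | step 7 | 1-(2,6-difluoro-4-hydroxyphenyl)ethan-1-one | CC(=O)c1c(F)cc(O)cc1F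
F2 | step 7 | 1-[4-(benzyloxy)-2,6-difluorophenyl]ethan-1-one | CC(=O)c1c(F)cc(OCc2ccccc2)cc1F
F3 | step 7 | lithium 1-[4-(benzyloxy)-2,6-difluorophenyl]ethen-1-olate | [Li+].[O-]C(=C)c1c(F)cc(OCc2ccccc2)cc1F
F4 | step 7 | 1-[4-(benzyloxy)-2,6-difluorophenyl]-3-(4-{2-(benzyloxy)-4-[3-(2,6-difluoro-4-methoxyphenyl)-3-oxopropanoyl]phenoxy}-3-methoxyphenyl)propane-1,3-dione | COc1cc(F)c(C(=O)CC(=O)c2ccc(Oc3ccc(C(=O)CC(=O)c4c(F)cc(OCc5ccccc5)cc4F)cc3OC)c(OCc5ccccc5)c2)c(F)c1
F5 | step 7 | 7-(benzyloxy)-2-{4-[2-(benzyloxy)-4-(5-fluoro-7-methoxy-4-oxo-4H-chromen-2-yl)phenoxy]-3-methoxyphenyl}-5-fluoro-4H-chromen-4-one | COc1cc(F)c2c(=O)cc(-c3ccc(Oc4ccc(-c5cc(=O)c6c(F)cc(OCc7ccccc7)cc6o5)cc4OC)c(OCc7ccccc7)c3)oc2c1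
F6 | step 6 | 4-{2-(benzyloxy)-4-[3-(2,6-difluoro-4-methoxyphenyl)-3-oxopropanoyl]phenoxy}-3-methoxybenzoic acid | OC(=O)c1ccc(Oc2ccc(C(=O)CC(=O)c3c(F)cc(OC)cc3F)cc2OCc2ccccc2)c(OC)c1
F7 | step 6 | 1-(2-(benzyloxy)-4-{4-[(1H-imidazol-1-yl)carbonyl]-2-methoxyphenoxy}phenyl)-3-(2,6-difluoro-4-methoxyphenyl)propane-1,3-dione | O=C(c1ccc(Oc2ccc(C(=O)CC(=O)c3c(F)cc(OC)cc3F)cc2OCc2ccccc2)c(OC)c1)n1ccnc1
F8 | step 8 | 7-(benzyloxy)-2-{4-[2-(benzyloxy)-4-(5-hydroxy-7-methoxy-4-oxo-4H-chromen-2-yl)phenoxy]-3-methoxyphenyl}-5-hydroxy-4H-chromen-4-one | COc1cc(O)c2c(=O)cc(-c3ccc(Oc4ccc(-c5cc(=O)c6c(O)cc(OCc7ccccc7)cc6o5)cc4OC)c(OCc7ccccc7)c3)oc2c1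
F9 | step 9 | 3,3″-dilithio derivative of 15 (lithium at C3 of each chromen-4-one) | COc1cc(OCc2ccccc2)c2c(=O)c([Li])c(-c3ccc(Oc4ccc(-c5oc6cc(OCc7ccccc7)cc(OCc7ccccc7)c6c(=O)c5[Li])cc4OC)c(OCc7ccccc7)c3)oc2c1
F10 | step 9 | 3,3″-bis(dimethoxyboryl) derivative of 15 (B(OMe)2 at C3 of each chromen-4-one) | COc1cc(OCc2ccccc2)c2c(=O)c(B(OC)OC)c(-c3ccc(Oc4ccc(-c5oc6cc(OCc7ccccc7)cc(OCc7ccccc7)c6c(=O)c5B(OC)OC)cc4OC)c(OCc7ccccc7)c3)oc2c1
A1 | alternative 1 | 6-[(E)-4-{4-[2-(benzyloxy)-4-(1,3-dioxolan-2-yl)phenoxy]-3-methoxyphenyl}-2-oxobut-3-en-1-yl]-4-hydroxy-2H-pyran-2-one | O=C(/C=C/c1ccc(Oc2ccc(C3OCCO3)cc2OCc2ccccc2)c(OC)c1)Cc1cc(O)cc(=O)o1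
A2 | alternative 1 | (E)-3-{4-[2-(benzyloxy)-4-(1,3-dioxolan-2-yl)phenoxy]-3-methoxyphenyl}-1-(2,4,6-trihydroxyphenyl)prop-2-en-1-one | O=C(/C=C/c1ccc(Oc2ccc(C3OCCO3)cc2OCc2ccccc2)c(OC)c1)c1c(O)cc(O)cc1O
A3 | alternative 2 | 2-iodo-5-methoxybenzene-1,3-diol | COc1cc(O)c(I)c(O)c1
A4 | alternative 2 | 2-(benzyloxy)-4-ethynyl-1-{2-methoxy-4-[(triisopropylsilyl)ethynyl]phenoxy}benzene | C#Cc1ccc(Oc2ccc(C#C[Si](C(C)C)(C(C)C)C(C)C)cc2OC)c(OCc2ccccc2)c1
A5 | alternative 2 | 2-{3-(benzyloxy)-4-[2-methoxy-4-(triisopropylsilylethynyl)phenoxy]phenyl}-5-hydroxy-7-methoxy-4H-chromen-4-one | COc1cc(O)c2c(=O)cc(-c3ccc(Oc4ccc(C#C[Si](C(C)C)(C(C)C)C(C)C)cc4OC)c(OCc5ccccc5)c3)oc2c1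
A6 | alternative 3 | 5,7-bis(benzyloxy)-2,2-dimethyl-4H-1,3-benzodioxin-4-one | CC1(C)OC(=O)c2c(OCc3ccccc3)cc(OCc3ccccc3)cc2O1
A7 | alternative 3 | 2-(benzyloxy)-1-{4-[2-(benzyloxy)-4-bromophenoxy]-3-methoxyphenyl}ethan-1-one | O=C(COCc1ccccc1)c1ccc(Oc2ccc(Br)cc2OCc2ccccc2)c(OC)c1
A8 | alternative 3 | 3,5,7-tris(benzyloxy)-2-{4-[2-(benzyloxy)-4-bromophenoxy]-3-methoxyphenyl}-4H-chromen-4-one | O=c1c(OCc3ccccc3)c(-c2ccc(Oc3ccc(Br)cc3OCc3ccccc3)c(OC)c2)oc2cc(OCc3ccccc3)cc(OCc3ccccc3)c12
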